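**Retrosynthetic overview**

1. Labdane numbering is used: ring A = C1–C5 and C10, ring B = C5–C10, C18 (CH3) and C19 (CO2H) on C4, C20 on C10, C17 on C8, chain C11–C16 on C9. The route rests on the C3(O)–C4(CH3)(C19) unit of ring A, a β-oxy carbonyl group with quaternary C4 and the C3 oxygen cis to C18.
2. Last disconnections: C3 acetate and C19 acid from a silyl ether and a 2-(trimethylsilyl)ethyl ester; C8=C17 by Wittig methylenation; the C13(=C16)–C14=C15 diene by ethylene–alkyne metathesis of a C13≡C14 alkyne grown from a C9 allyl group (C11–C13).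
3. C10–C20 and C9–C11 by conjugate methylation of a ring B C9=C10 enone (C8 ketone) and allylation of its enolate; the enone by Birch reduction of an anisole ring that is ring B in latent form, C5 being set on conjugation.
4. Ring A, the C3–C4 bond and the C4 stereocentre by ring contraction: in the anti epoxy silyl ether of a benzo-fused cycloheptenol, C3 migrates from C19 to the benzylic C4 and C19 becomes the aldehyde.
5. The seven-membered precursor comes from 2-methoxybenzosuberone (desaturation, MeLi, oxidative transposition, CBS reduction, silylation, epoxidation). Ring order: arene (latent ring B) bought, ring A closed in step 7, ring B unveiled in steps 9–12.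

Key step: step 7

Remark: as drawn, the target is a cis-fused decalin, (3R,4R,5S,9S,10R) in labdane numbering. H5, C20, the C9 chain and C19 lie on one face; the C3 oxygen and C18 lie on the other. The route is planned for this arrangement.

**Route**

Step 1
Reactants: 1 2-methoxybenzosuberone
Product: 2 2-methoxy-8,9-dihydro-5H-benzo[7]annulen-5-one
Conditions: IBX (1.3 equiv), 4-methoxypyridine N-oxide, DMSO, 25 °C
Reagents that add atoms: none
Why: IBX dehydrogenation of a ketone to its enone through the enol; only C6 carries α-hydrogens, so C6=C7 is the only possible position, and the N-oxide-moderated reagent at room temperature should limit further desaturation to the benzotropone.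

Step 2
Reactants: 2 2-methoxy-8,9-dihydro-5H-benzo[7]annulen-5-one; 3 methyllithium
Product: 4 racemic 2-methoxy-5-methyl-8,9-dihydro-5H-benzo[7]annulen-5-ol
Conditions: MeLi, Et2O, −78 °C; aq NH4Cl
Reagents that add atoms: none
Why: 1,2-addition of the hard organolithium to the aryl vinyl ketone, which has no α-hydrogen to enolise, should give the tertiary allylic alcohol, whose stereocentre is destroyed in the next step.

Step 3
Reactants: 4 racemic tertiary allylic alcohol
Product: 5 2-methoxy-5-methyl-8,9-dihydro-7H-benzo[7]annulen-7-one
Conditions: pyridinium chlorochromate (C5H5NH)[CrO3Cl], 4 Å sieves, CH2Cl2, 20 °C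
Reagents that add atoms: pyridinium chlorochromate, [O-][Cr](=O)(=O)Cl.c1cc[nH+]cc1
Why: Babler–Dauben oxidative transposition, in which the tertiary chromate ester undergoes a [3,3] shift to the secondary allylic chromate at C7, which is oxidised to the enone conjugated through C5=C6 with the anisole ring.

Step 4
Reactants: 5 transposed enone
Product: 6 (7R)-2-methoxy-5-methyl-8,9-dihydro-7H-benzo[7]annulen-7-ol
Conditions: (S)-2-methyl-CBS-oxazaborolidine (10 mol%), BH3·SMe2, THF, −20 °C; MeOH
Reagents that add atoms: none
Why: Corey–Bakshi–Shibata reduction in which the alkenyl side of the enone acts as the large group, so the (S)-catalyst should deliver hydride to give the (R)-allylic alcohol (C3 of the target), 1,2-reduction being faster than hydroboration of the conjugated trisubstituted alkene.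

Step 5
Reactants: 6 (R)-allylic alcohol
Product: 7 (R)-allylic tert-butyldimethylsilyl ether
Conditions: TBSCl, imidazole, DMF, 20 °C
Reagents that add atoms: tert-butyldimethylsilyl chloride, CC(C)(C)[Si](C)(C)Cl
Why: silylation of the secondary alcohol under basic conditions that do not ionise the allylic, aryl-conjugated carbinol.

Step 6
Reactants: 7 (R)-allylic silyl ether
Product: 8 anti epoxy silyl ether (epoxide across C4 and C19, oxygen trans to the C3 silyloxy group)
Conditions: dimethyldioxirane, acetone, −20 °C; evaporate, use crude
Reagents that add atoms: dimethyldioxirane, CC1(C)OO1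
Why: electrophilic epoxidation of the electron-rich trisubstituted styrene-type alkene from the face opposite the bulky silyloxy group on the adjacent carbon should set C4 and C19, and the neutral dioxirane conditions preserve the acid-labile para-methoxybenzylic epoxide.

Step 7
Reactants: 8 anti epoxy silyl ether
Product: 9 (1R,2R)-2-[(tert-butyldimethylsilyl)oxy]-6-methoxy-1-methyl-1,2,3,4-tetrahydronaphthalene-1-carbaldehyde
Conditions: methylaluminium bis(4-bromo-2,6-di-tert-butylphenoxide) (20 mol%, stock solution), CH2Cl2, −78 °C; aq NaF
Reagents that add atoms: none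
Why: the bulky, oxophilic aluminium phenoxide binds the epoxide oxygen and weakens the C4–O bond at the tertiary, para-methoxybenzylic carbon, and as this bond breaks the C19–C3 bond shifts to C4 on the face opposite the departing oxygen while C19=O forms; this is the organoaluminium-promoted rearrangement of 2,3-epoxy silyl ethers to β-silyloxy aldehydes, a semipinacol-type 1,2-shift, applied here to a ring-fused benzylic epoxide. Ring A is closed by this 1,2-alkyl shift as a contraction of the seven-membered ring to a six-membered one and not by a cyclisation, the C3–C19 bond being the one given up. The new stereocentre C4 is set by inversion at the migration terminus, so the epoxide configuration, itself relayed from C3 in step 6, fixes it, and C3 migrates with retention; the anti epoxide should therefore give the C3 oxygen cis to C18 and trans to the formyl carbon C19. The step needs migration of C3 in place of the hydride shift from C19 (which would give a seven-membered α-silyloxy ketone) or proton loss from C18; this should be secured by the strain released on going from the seven- to the six-membered ring, by the migratory aptitude of the silyloxy-bearing carbon under a Lewis acid too bulky to chelate, and by the low temperature, which keeps the cation from becoming free. The product can neither enolise nor eliminate because C4 is quaternary.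

Step 8
Reactants: 9 silyloxy aldehyde
Product: 10 (1R,2R)-2-[(tert-butyldimethylsilyl)oxy]-6-methoxy-1-methyl-1,2,3,4-tetrahydronaphthalene-1-carboxylic acid
Conditions: NaClO2, NaH2PO4, 2-methylbut-2-ene, t-BuOH/H2O, 20 °C
Reagents that add atoms: sodium chlorite, [Na+].[O-]Cl=O
Why: Pinnick oxidation of the hindered, non-enolisable aldehyde under buffered conditions in which the silyl ether survives and the alkene scavenger keeps hypochlorite from the anisole ring.

Step 9
Reactants: 10 tetralin carboxylic acid
Product: 12 (1R,2R)-2-[(tert-butyldimethylsilyl)oxy]-1-methyl-6-oxo-1,2,3,4,5,6,7,8-octahydronaphthalene-1-carboxylic acid (C8 ketone with C5=C10 alkene), via Birch diene acid 11 (not isolated)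
Conditions: Li, NH3(l), t-BuOH, THF, −78 → −33 °C; NH4Cl; then (CO2H)2, THF/H2O, 20 °C
Reagents that add atoms: water, O
Why: Birch reduction of the anisole ring, with the carboxyl group protected as its lithium carboxylate, should give the 1-methoxy-1,4-diene in which the oxygen- and alkyl-bearing carbons C8, C5 and C10 stay sp2, and oxalic acid then hydrolyses only the enol ether to the C8 ketone, leaving the tetrasubstituted C5=C10 alkene and the silyl ether untouched.

Step 10
Reactants: 12 β,γ-unsaturated keto acid
Product: 13 2-(trimethylsilyl)ethyl ester of 12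
Conditions: Me3SiCH2CH2OH, PPh3, DIAD, THF, 0 → 20 °C
Reagents that add atoms: 2-(trimethylsilyl)ethanol, C[Si](C)(C)CCO
Why: Mitsunobu esterification, in which the hindered carboxylate is the nucleophile at the primary carbon of the activated alcohol, so the neopentyl-type acid is esterified without any reaction at its own carbonyl.

Step 11
Reactants: 13 β,γ-unsaturated keto ester
Product: 14 conjugated enone ester (C8 ketone, C9=C10, H5 cis to the ester carbon C19)
Conditions: DBU (0.2 equiv), CH2Cl2, 20 °C
Reagents that add atoms: none
Why: base-catalysed conjugation of the β,γ- to the α,β-unsaturated ketone through the dienolate, whose γ-protonation at C5 should occur axially on the face opposite the pseudoaxial C18 methyl group and give the epimer that is also thermodynamically preferred, with H5 cis to C19 and C6 equatorial on ring A.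

Step 12
Reactants: 14 conjugated enone ester; 3 methyllithium; 15 allyl iodide
Product: 17 C9-allyl cis-fused decalone (C20 cis to H5 and the allyl group cis to C20), via lithium enolate 16 (not isolated)
Conditions: CuI, MeLi (2 equiv per Cu), Et2O, −20 °C, then 14, 0 °C; then allyl iodide, DMPU, THF, −40 → 20 °C
Reagents that add atoms: none
Why: Gilman cuprate conjugate addition followed by enolate C-allylation, in which the methyl group should enter C10 on the face of H5 (the cis-fused outcome usual for Δ1(9)-octalones) and away from the axial C18 methyl group, and allyl iodide should attack the regiodefined enolate at C9 from the convex face to give the equatorial allyl group cis to C20, the epimer also favoured on equilibration at this enolisable centre.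

Step 13
Reactants: 17 C9-allyl decalone
Product: 19 C13 primary alcohol (3-hydroxypropyl ketone), via catechol boronate 18 (not isolated)
Conditions: catecholborane, RhCl(PPh3)3 (2 mol%), THF, 20 °C; then NaOH, H2O2, H2O, 0 °C
Reagents that add atoms: hydrogen peroxide, OO
Why: rhodium-catalysed hydroboration with catecholborane is selective for a terminal alkene in the presence of a ketone and places boron on the terminal carbon C13, and oxidation with retention gives the primary alcohol.

Step 14
Reactants: 19 C13 primary alcohol
Product: 20 C13 aldehyde (3-oxopropyl ketone)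
Conditions: Dess–Martin periodinane, CH2Cl2, 0 → 20 °C
Reagents that add atoms: none
Why: Dess–Martin oxidation of the primary alcohol to the aldehyde under non-basic conditions, which would also return any C8 alcohol formed in step 13 to the ketone.

Step 15
Reactants: 20 C13 aldehyde
Product: 21 C13≡C14 terminal alkyne (but-3-yn-1-yl ketone)
Conditions: dimethyl (1-diazo-2-oxopropyl)phosphonate, K2CO3, MeOH, 0 °C
Reagents that add atoms: dimethyl (1-diazo-2-oxopropyl)phosphonate, COP(=O)(OC)C(=[N+]=[N-])C(C)=O
Why: Ohira–Bestmann homologation, in which the diazomethylphosphonate anion adds to the aldehyde much faster than to the hindered C8 ketone and the alkylidene carbene rearranges to the alkyne; low temperature and short contact should limit intramolecular aldol reaction of the δ-keto aldehyde, and carbonate leaves C9 as its more stable equatorial epimer.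

Step 16
Reactants: 21 terminal alkyne
Product: 22 diene ketone (3-methylidenepent-4-en-1-yl chain on C9)
Conditions: ethylene (1–4 atm), second-generation Grubbs catalyst RuCl2(=CHPh)(H2IMes)(PCy3) (5 mol%), CH2Cl2, 25–40 °C
Reagents that add atoms: ethylene, C=C
Why: ethylene–alkyne cross-enyne metathesis, in which the ruthenium methylidene adds to the terminal alkyne and the vinylcarbene is released by ethylene, turns C13≡C14 into the 2-substituted buta-1,3-diene C13(=C16)–C14=C15 with no other alkene present to compete.

Step 17
Reactants: 22 diene ketone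
Product: 23 fully protected triene (C8=C17 installed)
Conditions: Ph3PCH3Br, KOtBu, THF/toluene, 20 → 60 °C
Reagents that add atoms: methyltriphenylphosphonium bromide, C[P+](c1ccccc1)(c1ccccc1)c1ccccc1.[Br-]
Why: Wittig methylenation of the hindered C8 ketone with excess ylide, to which the diene and the neopentyl-type ester are inert, while C9 keeps (or equilibrates to) the favoured equatorial configuration before the exocyclic alkene locks it.

Step 18
Reactants: 23 fully protected triene
Product: 24 3-hydroxy acid
Conditions: Bu4NF (excess), THF, 20 → 50 °C; aq NH4Cl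
Reagents that add atoms: none
Why: fluoride attacks both silicon atoms, so that β-fragmentation of the 2-(trimethylsilyl)ethyl ester frees the carboxylate without attack at the hindered carbonyl and Si–O cleavage frees the C3 alcohol.

Step 19
Reactants: 24 3-hydroxy acid
Product: 25 target, (3R,4R,5S,9S,10R)-3-acetoxylabda-8(17),13(16),14-trien-19-oic acid
Conditions: Ac2O, pyridine, DMAP (cat.), CH2Cl2, 20 °C; aq NaHCO3/THF, then acidify to pH 3
Reagents that add atoms: acetic anhydride, CC(=O)OC(C)=O
Why: DMAP-catalysed acetylation of the equatorial secondary alcohol, any mixed anhydride at the hindered carboxyl being hydrolysed in the bicarbonate work-up.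

**Compound list**

1 | 2-methoxy-6,7,8,9-tetrahydro-5H-benzo[7]annulen-5-one | COc1ccc2c(c1)CCCCC2=O | starting material
2 | 2-methoxy-8,9-dihydro-5H-benzo[7]annulen-5-one | COc1ccc2c(c1)CCC=CC2=O | intermediate
3 | methyllithium | [Li]C | starting material
4 | racemic 2-methoxy-5-methyl-8,9-dihydro-5H-benzo[7]annulen-5-ol | COc1ccc2c(c1)CCC=CC2(C)O | intermediate
5 | 2-methoxy-5-methyl-8,9-dihydro-7H-benzo[7]annulen-7-one | COc1ccc2c(c1)CCC(=O)C=C2C | intermediate
6 | (7R)-2-methoxy-5-methyl-8,9-dihydro-7H-benzo[7]annulen-7-ol | COc1ccc2c(c1)CC[C@@H](O)C=C2C | intermediate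
7 | tert-butyl{[(7R)-2-methoxy-5-methyl-8,9-dihydro-7H-benzo[7]annulen-7-yl]oxy}dimethylsilane | COc1ccc2c(c1)CC[C@@H](O[Si](C)(C)C(C)(C)C)C=C2C | intermediate
8 | (5R,6S,7R)-7-[(tert-butyldimethylsilyl)oxy]-5,6-epoxy-2-methoxy-5-methyl-6,7,8,9-tetrahydro-5H-benzo[7]annulene (epoxide oxygen anti to the silyloxy group) | COc1ccc2c(c1)CC[C@@H](O[Si](C)(C)C(C)(C)C)[C@@H]1O[C@]21C | intermediate
9 | (1R,2R)-2-[(tert-butyldimethylsilyl)oxy]-6-methoxy-1-methyl-1,2,3,4-tetrahydronaphthalene-1-carbaldehyde | COc1ccc2c(c1)CC[C@@H](O[Si](C)(C)C(C)(C)C)[C@]2(C)C=O | intermediate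
10 | (1R,2R)-2-[(tert-butyldimethylsilyl)oxy]-6-methoxy-1-methyl-1,2,3,4-tetrahydronaphthalene-1-carboxylic acid | COc1ccc2c(c1)CC[C@@H](O[Si](C)(C)C(C)(C)C)[C@]2(C)C(=O)O | intermediate
11 | (1R,2R)-2-[(tert-butyldimethylsilyl)oxy]-6-methoxy-1-methyl-1,2,3,4,5,8-hexahydronaphthalene-1-carboxylic acid | COC1=CCC2=C(C1)CC[C@@H](O[Si](C)(C)C(C)(C)C)[C@]2(C)C(=O)O | intermediate (not isolated)
12 | (1R,2R)-2-[(tert-butyldimethylsilyl)oxy]-1-methyl-6-oxo-1,2,3,4,5,6,7,8-octahydronaphthalene-1-carboxylic acid | O=C1CCC2=C(C1)CC[C@@H](O[Si](C)(C)C(C)(C)C)[C@]2(C)C(=O)O | intermediate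
13 | 2-(trimethylsilyl)ethyl (1R,2R)-2-[(tert-butyldimethylsilyl)oxy]-1-methyl-6-oxo-1,2,3,4,5,6,7,8-octahydronaphthalene-1-carboxylate | O=C1CCC2=C(C1)CC[C@@H](O[Si](C)(C)C(C)(C)C)[C@]2(C)C(=O)OCC[Si](C)(C)C | intermediate
14 | 2-(trimethylsilyl)ethyl (1R,2R,8aS)-2-[(tert-butyldimethylsilyl)oxy]-1-methyl-6-oxo-1,2,3,4,6,7,8,8a-octahydronaphthalene-1-carboxylate | O=C1CC[C@H]2C(=C1)CC[C@@H](O[Si](C)(C)C(C)(C)C)[C@]2(C)C(=O)OCC[Si](C)(C)C | intermediate
15 | allyl iodide (3-iodoprop-1-ene) | C=CCI | starting material
16 | lithium enolate (C8–OLi, C8=C9) of the 10-methyl cis-fused decalone ester, C20 cis to H5 | [Li]OC1=C[C@@]2(C)CC[C@@H](O[Si](C)(C)C(C)(C)C)[C@](C)(C(=O)OCC[Si](C)(C)C)[C@H]2CC1 | intermediate (not isolated)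
17 | 2-(trimethylsilyl)ethyl 2-[(tert-butyldimethylsilyl)oxy]-1,4a-dimethyl-6-oxo-5-(prop-2-en-1-yl)decahydronaphthalene-1-carboxylate, cis-fused, all centres as in 25 | C=CC[C@H]1C(=O)CC[C@H]2[C@]1(C)CC[C@@H](O[Si](C)(C)C(C)(C)C)[C@]2(C)C(=O)OCC[Si](C)(C)C | intermediate
18 | B-alkyl catechol boronate of 17 (boron on C13), all centres as in 25 | c1ccc2OB(CCC[C@H]3C(=O)CC[C@H]4[C@]3(C)CC[C@@H](O[Si](C)(C)C(C)(C)C)[C@]4(C)C(=O)OCC[Si](C)(C)C)Oc2c1 | intermediate (not isolated)
19 | 5-(3-hydroxypropyl) analogue of 17 | OCCC[C@H]1C(=O)CC[C@H]2[C@]1(C)CC[C@@H](O[Si](C)(C)C(C)(C)C)[C@]2(C)C(=O)OCC[Si](C)(C)C | intermediate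
20 | 5-(3-oxopropyl) analogue of 17 | O=CCC[C@H]1C(=O)CC[C@H]2[C@]1(C)CC[C@@H](O[Si](C)(C)C(C)(C)C)[C@]2(C)C(=O)OCC[Si](C)(C)C | intermediate
21 | 5-(but-3-yn-1-yl) analogue of 17 | C#CCC[C@H]1C(=O)CC[C@H]2[C@]1(C)CC[C@@H](O[Si](C)(C)C(C)(C)C)[C@]2(C)C(=O)OCC[Si](C)(C)C | intermediate
22 | 5-(3-methylidenepent-4-en-1-yl) analogue of 17 (C8 ketone) | C=CC(=C)CC[C@H]1C(=O)CC[C@H]2[C@]1(C)CC[C@@H](O[Si](C)(C)C(C)(C)C)[C@]2(C)C(=O)OCC[Si](C)(C)C | intermediate
23 | 2-(trimethylsilyl)ethyl 3-[(tert-butyldimethylsilyl)oxy]labda-8(17),13(16),14-trien-19-oate, all centres as in 25 | C=CC(=C)CC[C@H]1C(=C)CC[C@H]2[C@]1(C)CC[C@@H](O[Si](C)(C)C(C)(C)C)[C@]2(C)C(=O)OCC[Si](C)(C)C | intermediate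
24 | 3-hydroxylabda-8(17),13(16),14-trien-19-oic acid, all centres as in 25 | C=CC(=C)CC[C@H]1C(=C)CC[C@H]2[C@]1(C)CC[C@@H](O)[C@]2(C)C(=O)O | intermediate
25 | (1R,2R,4aR,5S,8aS)-2-acetoxy-1,4a-dimethyl-6-methylidene-5-(3-methylidenepent-4-en-1-yl)decahydronaphthalene-1-carboxylic acid | C=CC(=C)CC[C@H]1C(=C)CC[C@H]2[C@]1(C)CC[C@@H](OC(C)=O)[C@]2(C)C(=O)O | target

**Step count**

Total: 19 steps. Longest linear sequence: 19 steps, from 1.

**Steps most likely to fail**

Step 7. What may go wrong: hydride migration from C19 to C4 in place of C3 migration, proton loss from C18, or full ionisation to the para-methoxybenzylic cation with loss of the stereochemical relay. Fallback (sets out from 5, returns at 9): enone 5 is epoxidised enantioselectively by the nucleophilic route, with aqueous H2O2 and a 9-amino-9-deoxy-epi-cinchona alkaloid salt as iminium catalyst. The pseudo-enantiomer that places the oxygen as in 8 is used, and this gives the epoxy ketone F1. BF3·OEt2 in CH2Cl2 then brings about the classical acyl shift of an α,β-epoxy ketone, the reaction that contracts isophorone oxide to a formylcyclopentanone. The acyl carbon C3 moves from C19 to the benzylic C4 with inversion and gives the ring-contracted keto aldehyde F2. Me4NBH(OAc)3 in MeCN/AcOH reduces the aldehyde, and the resulting C19 alkoxyborohydride delivers hydride to the C3 ketone from the C19 face (Evans–Saksena-type delivery). This should give the diol F3 with the C3 hydroxyl cis to C18. TEMPO/PhI(OAc)2 oxidises only the primary alcohol to the hydroxy aldehyde F4, and TBSOTf/2,6-lutidine gives 9.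

Step 12. What may go wrong: slow 1,4-addition at the hindered C10, followed by proton exchange between the enolate and the product during the slow allylation at the neopentyl C9, which moves the enolate to C7 and leads to C7-allyl and diallyl ketones. Fallback (sets out from 14, returns at 17): Me2CuLi is added in the presence of Me3SiCl (THF, −78 °C), which accelerates the conjugate addition and traps the enolate as the regiodefined trimethylsilyl enol ether F5. F5 is then allylated under neutral conditions with allyl methyl carbonate, Pd2(dba)3 and dppe in THF at 65 °C (Tsuji allylation of a silyl enol ether). The methoxide released on oxidative addition unmasks the enolate only at C9.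

Step 6. What may go wrong: insufficient facial discrimination by the silyl ether in the flexible seven-membered ring, and opening of the very acid-sensitive epoxide. Fallback (sets out from 5, returns at 8): the enantiomeric catalyst, (R)-2-methyl-CBS-oxazaborolidine with BH3·SMe2, gives the (S)-alcohol F6. Hydroxyl-directed epoxidation with VO(acac)2 and t-BuOOH places the oxygen syn to the hydroxyl and gives the syn epoxy alcohol F7, which already has the C4 and C19 configuration of 8. Mitsunobu inversion at C3 with 4-nitrobenzoic acid, PPh3 and DIAD gives the anti ester F8. K2CO3 in MeOH frees the anti epoxy alcohol F9, and TBSCl/imidazole gives 8.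

**Further compounds**

F1 | step 7 | epoxy ketone of 5 (C4–C19 epoxide configured as in 8, C3 ketone) | COc1ccc2c(c1)CCC(=O)[C@@H]1O[C@]21C
F2 | step 7 | 6-methoxy-1-methyl-2-oxo-1,2,3,4-tetrahydronaphthalene-1-carbaldehyde, C4 configured as in 9 | COc1ccc2c(c1)CCC(=O)[C@]2(C)C=O
F3 | step 7 | 1-(hydroxymethyl)-6-methoxy-1-methyl-1,2,3,4-tetrahydronaphthalen-2-ol, hydroxyl cis to methyl | COc1ccc2c(c1)CC[C@@H](O)[C@]2(C)CO
F4 | step 7 | 2-hydroxy-6-methoxy-1-methyl-1,2,3,4-tetrahydronaphthalene-1-carbaldehyde, hydroxyl cis to methyl | COc1ccc2c(c1)CC[C@@H](O)[C@]2(C)C=O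
F5 | step 12 | trimethylsilyl enol ether (C8–OSiMe3, C8=C9) of the 10-methyl cis-fused decalone ester | C[Si](C)(C)OC1=C[C@@]2(C)CC[C@@H](O[Si](C)(C)C(C)(C)C)[C@](C)(C(=O)OCC[Si](C)(C)C)[C@H]2CC1
F6 | step 6 | (7S)-2-methoxy-5-methyl-8,9-dihydro-7H-benzo[7]annulen-7-ol | COc1ccc2c(c1)CC[C@H](O)C=C2C
F7 | step 6 | syn epoxy alcohol (epoxide as in 8, C3 hydroxyl cis to the epoxide oxygen) | COc1ccc2c(c1)CC[C@H](O)[C@@H]1O[C@]21C
F8 | step 6 | anti epoxy 4-nitrobenzoate (C3 inverted) | COc1ccc2c(c1)CC[C@@H](OC(=O)c3ccc(cc3)[N+](=O)[O-])[C@@H]1O[C@]21C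
F9 | step 6 | anti epoxy alcohol (desilyl 8) | COc1ccc2c(c1)CC[C@@H](O)[C@@H]1O[C@]21C
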